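**Retrosynthetic overview**
1. The target is the twofold-symmetric C8–C8'' dimer of acacetin, and its only stereo-element is that biaryl axis. The axis is therefore disconnected last, by an atroposelective nickel-catalysed reductive homocoupling of an 8-iodoflavone (the new step), followed only by ester cleavage.
2. The coupling monomer is 8-iodo-4'-methoxy-5,7-bis(pivaloyloxy)flavone. It comes from the 5,7-dibenzyl ether (needed for C8-selective iodination) by debenzylation and pivaloylation; the 7-O-pivaloyl carbonyl is the directing handle for the nickel step.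
3. The flavone comes from oxidative cyclisation of a 2'-hydroxychalcone, itself made by Claisen–Schmidt condensation of di-O-benzyl phloroacetophenone (ring A) with 4-methoxybenzaldehyde (ring B).
4. Ring order: rings A and B are bought, ring C (the pyranone) is closed in step 3, and the two flavone units are joined in step 7.

Assumption: the SMILES carries no stereodescriptor and the only stereogenic element is the 8,8'' axis, so the (aR) [= (M)] atropisomer is taken as the target. SMILES cannot show the axis, so the descriptor is carried in the names. The sense of induction in step 7 is not assigned in advance; the hand of the ligand that gives (aR) is identified in the first run (CD couplet of 11).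

**Route**

Step 1
Reactants: 1 phloroacetophenone (2',4',6'-trihydroxyacetophenone)
Product: 2 di-O-benzyl phloroacetophenone (1-[2,4-bis(benzyloxy)-6-hydroxyphenyl]ethan-1-one)
Conditions: BnBr (2.1 equiv), K2CO3 (2.2 equiv), DMF, 0 °C to rt
Reagents that add atoms: benzyl bromide, BrCc1ccccc1
Why: Williamson ether synthesis; the para hydroxyl and one ortho hydroxyl are alkylated, while the last ortho hydroxyl is held in a strong hydrogen bond to the acetyl carbonyl and stays free.

Step 2
Reactants: 2 di-O-benzyl phloroacetophenone; 3 4-methoxybenzaldehyde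
Product: 4 (E)-2'-hydroxy-4',6'-bis(benzyloxy)-4-methoxychalcone
Conditions: KOH (50% aq., 10 equiv), EtOH, rt, 48 h; then 1 M HCl
Reagents that add atoms: none
Why: Claisen–Schmidt (crossed aldol) condensation of a methyl ketone with a non-enolisable aldehyde; dehydration gives the conjugated E-enone as the thermodynamic product.

Step 3
Reactants: 4 (E)-2'-hydroxy-4',6'-bis(benzyloxy)-4-methoxychalcone
Product: 6 di-O-benzylacacetin (5,7-bis(benzyloxy)-4'-methoxyflavone), via racemic 5,7-bis(benzyloxy)-4'-methoxyflavanone 5 (not isolated)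
Conditions: I2 (10 mol%), DMSO, 130 °C, 2 h
Reagents that add atoms: none
Why: Iodine-catalysed oxidative cyclisation of a 2'-hydroxychalcone; the only free phenol closes ring C by oxa-Michael addition, and iodine with DMSO as terminal oxidant dehydrogenates the flavanone, so its stereocentre is erased.

Step 4
Reactants: 6 di-O-benzylacacetin
Product: 7 5,7-bis(benzyloxy)-8-iodo-4'-methoxyflavone
Conditions: NIS (1.1 equiv), TFA (20 mol%), CH2Cl2–MeCN, 0 °C to rt, dark
Reagents that add atoms: N-iodosuccinimide, O=C1CCC(=O)N1I
Why: Electrophilic aromatic iodination; in 5,7-dialkoxyflavones C8 (ortho to O1 and the 7-alkoxy group, para to the 5-alkoxy group) is the most reactive and least hindered site, and alkylation of O5 removes the free chelated 5-OH that would steer iodine to C6 (confirmed by NOE from H6 to both OCH2Ph groups).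

Step 5
Reactants: 7 5,7-bis(benzyloxy)-8-iodo-4'-methoxyflavone
Product: 8 8-iodoacacetin (5,7-dihydroxy-8-iodo-4'-methoxyflavone)
Conditions: BCl3 (5 equiv), pentamethylbenzene (6 equiv), CH2Cl2, −78 to −40 °C; then H2O
Reagents that add atoms: none
Why: Lewis-acid debenzylation with a non-basic cation scavenger; at low temperature BCl3 cleaves benzyl aryl ethers but leaves the 4'-methyl ether and the aryl iodide alone, whereas hydrogenolysis would cleave the C–I bond.

Step 6
Reactants: 8 8-iodoacacetin
Product: 9 8-iodo-4'-methoxy-5,7-bis(pivaloyloxy)flavone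
Conditions: PivCl (5 equiv), Et3N (6 equiv), DMAP (0.5 equiv), CH2Cl2, rt to 40 °C
Reagents that add atoms: pivaloyl chloride, CC(C)(C)C(=O)Cl
Why: DMAP-catalysed O-acylation of both phenols; it places a coordinating, out-of-plane carbonyl group on O7 next to the C–I bond and masks the 5-OH/4-carbonyl site that would otherwise chelate nickel and manganese ions.

Step 7
Reactants: 9 8-iodo-4'-methoxy-5,7-bis(pivaloyloxy)flavone (two molecules)
Product: 10 (aR)-4',4'''-dimethoxy-5,5'',7,7''-tetrakis(pivaloyloxy)-8,8''-biflavone
Conditions: NiBr2(dme) (10 mol%), the appropriate enantiomer of iPr-BiOX [4,4'-diisopropyl-4,4',5,5'-tetrahydro-2,2'-bioxazole] (12 mol%), Mn powder (3 equiv), NaI (0.5 equiv), DMA, 40 °C, argon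
Reagents that add atoms: none
Why: Proposed new method: nickel-catalysed atroposelective reductive homocoupling of an 8-iodoflavone, in which zerovalent nickel inserts into the C8–I bond, Mn reduces the resulting divalent aryl nickel iodide to a monovalent aryl nickel that adds a second molecule of 9, and the trivalent diaryl nickel reductively eliminates the C8–C8'' bond; the 7-O-pivaloyl group stands perpendicular to ring A and its carbonyl can bind nickel in a six-membered chelate, so the two ortho flanks (flat ring oxygen O1 against the bulky coordinating ester) differ clearly, the two aryl ligands place their pivalates anti, and the twofold-symmetric bis(oxazoline) selects one of the two mirror-image anti arrangements, which fixes the axis at reductive elimination (four ortho oxygen substituents make the product axis stable at 40 °C); the closest known reaction type is the nickel-catalysed enantioselective reductive Ullmann homocoupling of ortho-halo aryl aldehydes and esters to axially chiral biaryls, together with the racemic copper Ullmann dimerisation of 8-iodoflavone ethers, and it has not been shown for halochromones, for O-acyl in place of C-acyl handles or for biaryls with four ortho oxygens.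

Step 8
Reactants: 10 (aR)-4',4'''-dimethoxy-5,5'',7,7''-tetrakis(pivaloyloxy)-8,8''-biflavone
Product: 11 (aR)-target
Conditions: K2CO3 (6 equiv), degassed MeOH–THF, rt to 40 °C; then 1 M HCl
Reagents that add atoms: none
Why: Base-mediated transesterification (methanolysis) of four activated aryl pivalates; the aryl methyl ethers and the flavone rings are inert, and the tetra-ortho-substituted axis does not rotate under these conditions, so the configuration set in step 7 is kept.

**Compound list**
1 | phloroacetophenone (2',4',6'-trihydroxyacetophenone) | CC(=O)c1c(O)cc(O)cc1O | starting material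
2 | 1-[2,4-bis(benzyloxy)-6-hydroxyphenyl]ethan-1-one | CC(=O)c1c(O)cc(OCc2ccccc2)cc1OCc1ccccc1 | intermediate
3 | 4-methoxybenzaldehyde | COc1ccc(C=O)cc1 | starting material
4 | (E)-2'-hydroxy-4',6'-bis(benzyloxy)-4-methoxychalcone | COc1ccc(/C=C/C(=O)c2c(O)cc(OCc3ccccc3)cc2OCc2ccccc2)cc1 | intermediate
5 | racemic 5,7-bis(benzyloxy)-4'-methoxyflavanone (not isolated) | COc1ccc(cc1)C1CC(=O)c2c(OCc3ccccc3)cc(OCc3ccccc3)cc2O1 | intermediate
6 | 5,7-bis(benzyloxy)-4'-methoxyflavone | COc1ccc(cc1)-c1cc(=O)c2c(OCc3ccccc3)cc(OCc3ccccc3)cc2o1 | intermediate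
7 | 5,7-bis(benzyloxy)-8-iodo-4'-methoxyflavone | COc1ccc(cc1)-c1cc(=O)c2c(OCc3ccccc3)cc(OCc3ccccc3)c(I)c2o1 | intermediate
8 | 5,7-dihydroxy-8-iodo-4'-methoxyflavone | COc1ccc(cc1)-c1cc(=O)c2c(O)cc(O)c(I)c2o1 | intermediate
9 | 8-iodo-4'-methoxy-5,7-bis(pivaloyloxy)flavone | COc1ccc(cc1)-c1cc(=O)c2c(OC(=O)C(C)(C)C)cc(OC(=O)C(C)(C)C)c(I)c2o1 | intermediate
10 | (aR)-4',4'''-dimethoxy-5,5'',7,7''-tetrakis(pivaloyloxy)-8,8''-biflavone | COc1ccc(cc1)-c1cc(=O)c2c(OC(=O)C(C)(C)C)cc(OC(=O)C(C)(C)C)c(c2o1)-c1c(OC(=O)C(C)(C)C)cc(OC(=O)C(C)(C)C)c2c(=O)cc(oc12)-c1ccc(OC)cc1 | intermediate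
11 | (aR)-target | COc1ccc(-c2cc(=O)c3c(O)cc(O)c(-c4c(O)cc(O)c5c(=O)cc(-c6ccc(OC)cc6)oc45)c3o2)cc1 | target

**Totals**
Total step count: 8. Longest linear sequence: 8 steps (fully linear; step 7 joins two molecules of 9).

**Three steps most likely to fail**

Step 7 (the proposed new coupling). The risks are hydrodeiodination of the hindered aryl nickel, slow formation of the tetra-ortho-substituted bond, and insufficient enantioselectivity; a modest ee could be raised by recrystallising 10. The fallback uses known chemistry, sets out from 7 and comes back at 11. Classical Ullmann homocoupling of 7 (activated Cu bronze, DMF, 150 °C) gives racemic 5,5'',7,7''-tetrakis(benzyloxy)-4',4'''-dimethoxy-8,8''-biflavone F1. Preparative HPLC on an amylose tris(3,5-dimethylphenylcarbamate) phase gives (aR)-5,5'',7,7''-tetrakis(benzyloxy)-4',4'''-dimethoxy-8,8''-biflavone F2. Hydrogenolysis (H2, Pd/C, THF–MeOH, rt) then removes the four benzyl groups to give 11.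

Step 4 (C8 against C6 or C3 iodination). If the flavone gives mixtures, the halogen is put in before ring C exists; this fallback sets out from 2 and comes back at 7. Ketone 2 is iodinated ortho to its chelated phenol (BnMe3N·ICl2, CaCO3, CH2Cl2–MeOH, rt) to give 1-[4,6-bis(benzyloxy)-2-hydroxy-3-iodophenyl]ethan-1-one F3; its remaining aryl proton shows NOE to both OCH2Ph groups. Claisen–Schmidt condensation with 3 (KOH, EtOH, rt) gives (E)-1-[4,6-bis(benzyloxy)-2-hydroxy-3-iodophenyl]-3-(4-methoxyphenyl)prop-2-en-1-one F4. I2 (cat.) in DMSO at 130 °C closes ring C through racemic 5,7-bis(benzyloxy)-8-iodo-4'-methoxyflavanone F5 (not isolated) to 7. Because only one phenol is free, the iodine next to it must become C8.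

Step 3 (the HI formed at 130 °C can cleave the chelation-activated 5-O-benzyl ether). The fallback builds ring C without an oxidation, by the Baker–Venkataraman route; it sets out from 2 and comes back at 6. Acylation of 2 with 4-methoxybenzoyl chloride in pyridine gives 2-acetyl-3,5-bis(benzyloxy)phenyl 4-methoxybenzoate F6. KOH in pyridine at 50 °C moves the aroyl group from oxygen to carbon to give 1-[2,4-bis(benzyloxy)-6-hydroxyphenyl]-3-(4-methoxyphenyl)propane-1,3-dione F7. Cyclodehydration (TsOH·H2O 10 mol%, toluene, 80 °C) gives 6.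

**Further compounds**
F1 | step 7 | racemic 5,5'',7,7''-tetrakis(benzyloxy)-4',4'''-dimethoxy-8,8''-biflavone | COc1ccc(cc1)-c1cc(=O)c2c(OCc3ccccc3)cc(OCc3ccccc3)c(c2o1)-c1c(OCc2ccccc2)cc(OCc2ccccc2)c2c(=O)cc(oc12)-c1ccc(OC)cc1
F2 | step 7 | (aR)-5,5'',7,7''-tetrakis(benzyloxy)-4',4'''-dimethoxy-8,8''-biflavone | COc1ccc(cc1)-c1cc(=O)c2c(OCc3ccccc3)cc(OCc3ccccc3)c(c2o1)-c1c(OCc2ccccc2)cc(OCc2ccccc2)c2c(=O)cc(oc12)-c1ccc(OC)cc1
F3 | step 4 | 1-[4,6-bis(benzyloxy)-2-hydroxy-3-iodophenyl]ethan-1-one | CC(=O)c1c(O)c(I)c(OCc2ccccc2)cc1OCc1ccccc1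
F4 | step 4 | (E)-1-[4,6-bis(benzyloxy)-2-hydroxy-3-iodophenyl]-3-(4-methoxyphenyl)prop-2-en-1-one | COc1ccc(/C=C/C(=O)c2c(O)c(I)c(OCc3ccccc3)cc2OCc2ccccc2)cc1
F5 | step 4 | racemic 5,7-bis(benzyloxy)-8-iodo-4'-methoxyflavanone (not isolated) | COc1ccc(cc1)C1CC(=O)c2c(OCc3ccccc3)cc(OCc3ccccc3)c(I)c2O1
F6 | step 3 | 2-acetyl-3,5-bis(benzyloxy)phenyl 4-methoxybenzoate | COc1ccc(cc1)C(=O)Oc1cc(OCc2ccccc2)cc(OCc2ccccc2)c1C(C)=O
F7 | step 3 | 1-[2,4-bis(benzyloxy)-6-hydroxyphenyl]-3-(4-methoxyphenyl)propane-1,3-dione | COc1ccc(cc1)C(=O)CC(=O)c1c(O)cc(OCc2ccccc2)cc1OCc1ccccc1
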